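The data were generated by integration for an exercise, noise included.

At 40.0 h the oak run holds 20% of X and 1% of Q, so the X share, X over all the charge no longer standing as Q, is 20.2%. This share is a reading at that one moment, not the final fate of a molecule of D.

| setting | birch | oak | flask |
|---|---|---|---|
| D | 0.50 M | 0.50 M | 0.50 M |
| E | 1.25 M | 1.25 M | 1.25 M |
| G | 2.5 mM | 10 mM | 5.0 mM |
| remark | run made earlier | run made earlier |  |
| time |  |  | 2.0 d |

| run | time / h | X / % | Q / % |
|---|---|---|---|
| birch | 6.00 | 8 | 34 |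
| birch | 12.0 | 8 | 36 |
| birch | 15.0 | 12 | 33 |
| birch | 20.0 | 14 | 26 |
| birch | 30.0 | 18 | 19 |
| birch | 40.0 | 19 | 11 |
| oak | 6.00 | 9 | 14 |
| oak | 12.0 | 11 | 6 |
| oak | 15.0 | 13 | 9 |
| oak | 20.0 | 15 | 7 |
| oak | 30.0 | 16 | 3 |
| oak | 40.0 | 20 | 1 |

(each reading ± 1.5 percentage points)

- ratio of X to Q at 6.0 min
- ratio of X to Q at 2.0 h
- ratio of X to Q at 2.0 d
- which of X and Q there is more of at 2.0 d

The birch run, with a quarter of oak's G, gives 21.3% at the same time, while a single reading scatters by 1.5 percentage points, so the share is read as not moving with G. My own reckoning therefore puts X in the flask, at 5.0 mM of G, near 20.2% of the charge at 2.0 d, a rough figure taken over from a reading at an earlier time. But that is one half of the ratio, and the other half is Q.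

The forecast gives 0.1 at 6.0 min, 0.13 at 2.0 h and 9 at 2.0 d, with X ahead, and expects X to “reach about 22% by 48 h”. Set beside my share, its last ratio asks for Q of 2.24%.

The flask gives 0.0417, 0.0955 and 5.85, with X ahead: 21.4% of X against 3.66% of Q.

    E + G + Q → G + Z (k = 0.0110 M⁻² s⁻¹)
    D + E ⇌ X (K = 120 M⁻¹, k = 1.37 × 10⁻⁶ M⁻¹ s⁻¹)
    E + G → J (k = 2.46 × 10⁻⁶ M⁻¹ s⁻¹)
    Q + G ⇌ X + G, rate k4*[G]*[Q] forward; the back reaction follows from the equilibrium constant (k = 0.00209 M⁻¹ s⁻¹)
    D + E ⇌ Q (K = 10.3 M⁻¹, k = 3.49 × 10⁻⁵ M⁻¹ s⁻¹)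

The flask's own X share is 22.2%, close to 20.2%, so the gap in the last ratio lies in Q. Up to 2.0 d the direct step from D and E has given 3.87% net, and in the run without the passing of Q into X the ratio at that time falls from 5.85 to 0.608, which is a part of the story. At 6.0 min the direct step is the largest single effect on the ratio, which falls from 0.0417 to 0.00190 in the run without it.

With 0.0085 M of G in the neighbour flask, the share again puts X near 20.2%. That neighbour computes to 20.4% of X and 1.98% of Q, a ratio of 10.3.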